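**Retrosynthetic overview**
1. Only ring C (the pyranone) is built. It is cut at C3–C2 and at O1–C8a, which leads back to enol silane 3 of 2-fluoro-4,6-dimethoxyacetophenone and 3,4,5-trimethoxybenzaldehyde 4.
2. In the forward direction both bonds form in one flask: a catalytic asymmetric Mukaiyama aldol addition (C3–C2, sets C2 as S), then a fluoride-relay SNAr closure of the C2 oxygen onto C8a (O1–C8a).
3. Enabling feature: C8a carries fluorine ortho to the C4 carbonyl; the C5 and C7 methoxy groups are both meta to C8a and do not oppose the Meisenheimer charge; C3 is the only enolisable carbon of the ketone and aldehyde 4 has none.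
4. Fluoroketone 2 comes from Friedel–Crafts acetylation of 1-fluoro-3,5-dimethoxybenzene 1; the fluorine is a temporary activating group that leaves in the key step as Me3SiF.
5. Ring order: rings A and B are present from the start, ring C is closed last.

Key step: step 3

Assumption: the oxazaborolidinone from (R)-tryptophan is taken to shield the Re face of boron-bound 4 (aldehyde bound syn to the indolylmethyl group, indole stacked on one face), so that 3 adds to the Si face; should the first run give the R aldol, the catalyst from (S)-tryptophan is used with no other change.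

**Step 1**
Reactants: 1 1-fluoro-3,5-dimethoxybenzene
Product: 2 1-(2-fluoro-4,6-dimethoxyphenyl)ethan-1-one
Conditions: Ac2O (1.3 equiv), Sc(OTf)3 (10 mol%), MeNO2, 50 °C
Reagents that add atoms: acetic anhydride, CC(=O)OC(C)=O
Why: Friedel–Crafts acylation, in which the acylium ion should enter para to one methoxy group and ortho to the other (next to the small fluorine) rather than at the more hindered position between the two methoxy groups, while the deactivated product resists a second acylation and the catalytic triflate avoids the ether cleavage that stoichiometric AlCl3 can cause; any minor regioisomer is removed by crystallisation or chromatography.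

**Step 2**
Reactants: 2 1-(2-fluoro-4,6-dimethoxyphenyl)ethan-1-one
Product: 3 trimethyl{[1-(2-fluoro-4,6-dimethoxyphenyl)ethenyl]oxy}silane
Conditions: LDA (1.1 equiv), THF, −78 °C; TMSCl (1.2 equiv), −78 → 0 °C; pentane, filtration, bulb-to-bulb distillation
Reagents that add atoms: chlorotrimethylsilane, C[Si](C)(C)Cl
Why: Silyl enol ether formation by kinetic deprotonation of the only enolisable position (the acetyl CH3) and O-silylation of the lithium enolate, which at −78 °C should not attack the C–F bond; non-aqueous isolation keeps the labile enol silane intact.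

**Step 3**
Reactants: 3 trimethyl{[1-(2-fluoro-4,6-dimethoxyphenyl)ethenyl]oxy}silane; 4 3,4,5-trimethoxybenzaldehyde
Product: 7 (2S)-5,7-dimethoxy-2-(3,4,5-trimethoxyphenyl)-2,3-dihydro-4H-chromen-4-one, via silyl ether 5 (not isolated), via ammonium alkoxide 6 (not isolated)
Conditions: 4 (1.05 equiv), (R)-2-butyl-4-(1H-indol-3-ylmethyl)-3-(4-methylphenylsulfonyl)-1,3,2-oxazaborolidin-5-one (20 mol%, from N-tosyl-(R)-tryptophan and BuB(OH)2), EtCN, −78 °C; then Bu4N[Ph3SiF2] (0.3 equiv), −78 → −20 °C; pH 7 phosphate buffer
Reagents that add atoms: none
Why: Proposed new method: the step merges in one flask a chiral boron Lewis acid-catalysed Mukaiyama aldol addition (closest known type: oxazaborolidinone-catalysed addition of 1-aryl-1-silyloxyethenes to aromatic aldehydes with silyl transfer to the new oxygen) with a fluoride-relay desilylative SNAr etherification (closest known types: fluoride-catalysed coupling of silyl ethers with activated aryl fluorides, and SNAr ring closure of oxygen nucleophiles onto ortho-fluoroaryl ketones), a combination not yet shown for chroman-4-ones. Boron-bound aldehyde 4 is attacked at its Si face by the terminal carbon of 3 to form C3–C2 and silyl ether 5; fluoride from the silicate then frees alkoxide 6, which adds to C8a to give a Meisenheimer complex stabilised by the C4 carbonyl and expels fluoride, and that fluoride desilylates the next molecule of 5, so an initiating charge suffices and the standing concentration of base stays low. Ring C closes by this six-membered addition–elimination at C8a (6-endo-trig with respect to the vinylogous acyl fluoride F–C8a=C4a–C4=O); rings A and B are not touched. The single stereocentre C2 is set in the aldol stage by the catalyst, whose indole should shield the Re face of the aldehyde so that Si-face attack gives the S configuration, and the C–O bond formation takes place at the aryl carbon and leaves C2 unchanged. The step needs enantiofacial control (catalyst) and chemoselectivity for ring closure over retro-aldol cleavage and E1cB dehydration of 6, which the ortho-acyl activation of the only C–F bond, the favourable six-membered geometry, the low temperature and the substoichiometric fluoride should secure; regiochemistry is not in question because 3 has one nucleophilic carbon and 4 cannot enolise.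

**Compound list**
1 | 1-fluoro-3,5-dimethoxybenzene | COc1cc(F)cc(OC)c1 | starting material
2 | 1-(2-fluoro-4,6-dimethoxyphenyl)ethan-1-one | CC(=O)c1c(F)cc(OC)cc1OC | intermediate
3 | trimethyl{[1-(2-fluoro-4,6-dimethoxyphenyl)ethenyl]oxy}silane | C=C(O[Si](C)(C)C)c1c(F)cc(OC)cc1OC | intermediate
4 | 3,4,5-trimethoxybenzaldehyde | COc1cc(C=O)cc(OC)c1OC | starting material
5 | (3S)-1-(2-fluoro-4,6-dimethoxyphenyl)-3-(3,4,5-trimethoxyphenyl)-3-[(trimethylsilyl)oxy]propan-1-one | C[Si](C)(C)O[C@H](c1cc(OC)c(OC)c(OC)c1)CC(=O)c1c(F)cc(OC)cc1OC | intermediate
6 | tetrabutylammonium (1S)-3-(2-fluoro-4,6-dimethoxyphenyl)-3-oxo-1-(3,4,5-trimethoxyphenyl)propan-1-olate | [O-][C@H](c1cc(OC)c(OC)c(OC)c1)CC(=O)c1c(F)cc(OC)cc1OC.CCCC[N+](CCCC)(CCCC)CCCC | intermediate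
7 | (2S)-5,7-dimethoxy-2-(3,4,5-trimethoxyphenyl)-2,3-dihydro-4H-chromen-4-one (CNP0348225.1) | COc1cc(OC)c2c(c1)O[C@H](c1cc(OC)c(OC)c(OC)c1)CC2=O | target

**Step count**
Total steps: 3. Longest linear sequence: 3 steps (1 → 2 → 3 → 7).

**Steps most likely to fail**

1. Step 3 (proposed new method). The free alkoxide may revert by retro-aldol cleavage or lose water by E1cB elimination before it closes, or fluoride may open the product by a retro-oxa-Michael reaction; each would erode the enantiomeric purity or divert material to a chalcone. The fallback uses known chemistry, sets out from ketone 2 and returns at target 7 without ever generating an aldolate. Ketone 2 is formylated (HCO2Et, NaH, THF) to 3-(2-fluoro-4,6-dimethoxyphenyl)-3-oxopropanal F1, formed as its sodium enolate. On heating in DMF this closes by intramolecular SNAr of the enolate oxygen to 5,7-dimethoxy-4H-chromen-4-one F2. Asymmetric conjugate addition of 3,4,5-trimethoxyphenylboronic acid (OB(O)c1cc(OC)c(OC)c(OC)c1) to F2 then gives 7 directly, with Pd(OCOCF3)2 and (R)-4-tert-butyl-2-(pyridin-2-yl)-4,5-dihydrooxazole (or its antipode, whichever delivers the S configuration), NH4PF6, H2O, ClCH2CH2Cl, 60 °C; here the C2–aryl bond is made last.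

2. Step 1. The acetyl group may enter between the two methoxy groups, or the methyl ether next to the new ketone may be cleaved by the Lewis acid. The fallback sets out from 1 and returns at 2. Bromination with NBS in MeCN, which should go para to a methoxy group, gives 2-bromo-1-fluoro-3,5-dimethoxybenzene F3. Bromine–lithium exchange (n-BuLi, THF, −78 °C) gives (2-fluoro-4,6-dimethoxyphenyl)lithium F4, which is held at −78 °C to avoid aryne formation and acylated with N-methoxy-N-methylacetamide (CC(=O)N(C)OC) to give ketone 2 with no Lewis acid present.

3. Step 2. The enol silane may hydrolyse during isolation, or amine salts carried over may poison the boron catalyst of step 3. The fallback avoids the enol silane altogether; it sets out from 2 and 4 and returns at silyl ether 5, which then enters the fluoride stage of step 3. Claisen–Schmidt condensation of 2 with 4 (NaOH, EtOH, 0 °C → rt) gives (E)-1-(2-fluoro-4,6-dimethoxyphenyl)-3-(3,4,5-trimethoxyphenyl)prop-2-en-1-one F5. Copper-catalysed asymmetric conjugate borylation follows (CuCl, NaOt-Bu, (R)-1-[(S)-2-(diphenylphosphino)ferrocenyl]ethyldicyclohexylphosphine or its antipode, whichever gives the S product, B2pin2, MeOH, THF) and gives (S)-1-(2-fluoro-4,6-dimethoxyphenyl)-3-(4,4,5,5-tetramethyl-1,3,2-dioxaborolan-2-yl)-3-(3,4,5-trimethoxyphenyl)propan-1-one F6. Oxidation with NaBO3·4H2O (THF/H2O), with retention, gives (S)-1-(2-fluoro-4,6-dimethoxyphenyl)-3-hydroxy-3-(3,4,5-trimethoxyphenyl)propan-1-one F7, and TMSCl/imidazole (CH2Cl2, 0 °C) converts F7 into 5.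

**Further compounds**
F1 | step 3 | 3-(2-fluoro-4,6-dimethoxyphenyl)-3-oxopropanal (formed as its sodium enolate) | COc1cc(F)c(C(=O)CC=O)c(OC)c1
F2 | step 3 | 5,7-dimethoxy-4H-chromen-4-one | COc1cc(OC)c2c(c1)occc2=O
F3 | step 1 | 2-bromo-1-fluoro-3,5-dimethoxybenzene | COc1cc(F)c(Br)c(OC)c1
F4 | step 1 | (2-fluoro-4,6-dimethoxyphenyl)lithium | [Li]c1c(F)cc(OC)cc1OC
F5 | step 2 | (E)-1-(2-fluoro-4,6-dimethoxyphenyl)-3-(3,4,5-trimethoxyphenyl)prop-2-en-1-one | COc1cc(/C=C/C(=O)c2c(F)cc(OC)cc2OC)cc(OC)c1OC
F6 | step 2 | (S)-1-(2-fluoro-4,6-dimethoxyphenyl)-3-(4,4,5,5-tetramethyl-1,3,2-dioxaborolan-2-yl)-3-(3,4,5-trimethoxyphenyl)propan-1-one | CC1(C)OB(OC1(C)C)[C@H](c1cc(OC)c(OC)c(OC)c1)CC(=O)c1c(F)cc(OC)cc1OC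
F7 | step 2 | (S)-1-(2-fluoro-4,6-dimethoxyphenyl)-3-hydroxy-3-(3,4,5-trimethoxyphenyl)propan-1-one | O[C@H](c1cc(OC)c(OC)c(OC)c1)CC(=O)c1c(F)cc(OC)cc1OC
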